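**Retrosynthetic overview**

1. Ring A is numbered C1 (CH2CH2 chain to ring C), C2 (hydroquinone ring B), C3 (OH), C5 (OMe). Oxygen sits on C3 and C5 only, so ring A is read as an aromatized cyclohexane-1,3-dione methyl enol ether; debenzylation, dehydrogenation and O-methylation at C5 are taken off first.
2. The dione is opened at C1–C2 (conjugate addition) and C3–C4 (Claisen acylation). C2–C3 with ring B is a homogentisate ester; C4–C5–C6–C1 with the chain is a methyl enone whose β-carbon is C1.
3. The ester comes from homogentisic acid (esterify, benzylate); the enone from 3-(3-hydroxyphenyl)propanoic acid (benzylate, half-reduce, Wittig).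
4. Ring order: rings B and C are bought; ring A is the only ring built, first saturated in the annulation, then aromatized one step before the end.

Key step: step 6

Assumption: the ring A–ring B axis (three ortho substituents) is taken as freely rotating, so the target is treated as achiral; the ring-A stereocentres of 9–12 are racemic and vanish on aromatization.

**Route**

Step 1
Reactants: 1 homogentisic acid (2,5-dihydroxyphenylacetic acid)
Product: 2 methyl 2-(2,5-dihydroxyphenyl)acetate
Conditions: MeOH, H2SO4 (cat.), reflux, N2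
Reagents that add atoms: methanol, CO
Why: Fischer esterification driven by methanol as solvent; the acidic medium keeps the hydroquinone from air oxidation and reopens any benzofuranone lactone to the methyl ester.

Step 2
Reactants: 2 methyl 2-(2,5-dihydroxyphenyl)acetate
Product: 3 methyl 2-[2,5-bis(benzyloxy)phenyl]acetate
Conditions: BnBr (2.3 equiv), K2CO3, DMF, 50 °C, N2
Reagents that add atoms: benzyl bromide, BrCc1ccccc1
Why: Williamson etherification, in which K2CO3 ionizes only the two phenols (not the ester α-CH2) and the phenoxides displace bromide from BnBr, air being excluded to prevent quinone formation.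

Step 3
Reactants: 4 3-(3-hydroxyphenyl)propanoic acid
Product: 5 benzyl 3-(3-benzyloxyphenyl)propanoate
Conditions: BnBr (2.3 equiv), K2CO3, DMF, 60 °C
Reagents that add atoms: benzyl bromide, BrCc1ccccc1
Why: Williamson etherification of the phenoxide together with O-alkylation of the carboxylate, so that one operation masks the phenol and delivers an ester ready for half-reduction.

Step 4
Reactants: 5 benzyl 3-(3-benzyloxyphenyl)propanoate
Product: 6 3-(3-benzyloxyphenyl)propanal
Conditions: iBu2AlH (1.1 equiv), CH2Cl2, −78 °C; MeOH, then aq. potassium sodium tartrate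
Reagents that add atoms: none
Why: Partial reduction of an ester with iBu2AlH, in which the aluminium hemiacetal formed by one hydride transfer is stable at −78 °C and releases the aldehyde only on work-up, the aryl benzyl ether being inert.

Step 5
Reactants: 6 3-(3-benzyloxyphenyl)propanal; 7 1-(triphenylphosphoranylidene)propan-2-one
Product: 8 (E)-6-(3-benzyloxyphenyl)hex-3-en-2-one
Conditions: CH2Cl2, 40 °C
Reagents that add atoms: none
Why: Wittig olefination with a stabilized acyl ylide, which reacts with the unhindered aldehyde under thermodynamic control of the oxaphosphetane and should give the E-enone.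

Step 6
Reactants: 3 methyl 2-[2,5-bis(benzyloxy)phenyl]acetate; 8 (E)-6-(3-benzyloxyphenyl)hex-3-en-2-one
Product: 10 trans-4-[2,5-bis(benzyloxy)phenyl]-5-[2-(3-benzyloxyphenyl)ethyl]cyclohexane-1,3-dione (racemic), via keto ester Michael adduct 9 (not isolated)
Conditions: KOtBu (1.2 equiv), THF, 0 °C; then 8 (slow addition), 0 °C to 50 °C; aq. HCl
Reagents that add atoms: none
Why: KOtBu deprotonates ester 3 at its benzylic α-carbon (the most acidic C–H in the flask), the potassium enolate adds reversibly to the β-carbon of 8 to form C1–C2 of ring A (adduct 9), proton transfer moves the charge to the methyl ketone, and its terminal enolate acylates on the ester to form C3–C4 with loss of methoxide, after which deprotonation of the 1,3-dione makes the sequence irreversible. The closest known reaction type is the consecutive Michael–Claisen annulation of ester or malonate enolates with methyl enones, the classical route to dimedone and to 4,5-disubstituted cyclohexane-1,3-diones. Ring A closes in a 6-(enolendo)-exo-trig mode, favoured for enolates, whereas the internal ketone enolate could reach the ester only through a four-membered ring. The two new stereocentres are under thermodynamic control, since the aryl-bearing centre is α to a carbonyl and epimerizes (in the open adduct and through the enol on acidification) to the trans diequatorial isomer; both are erased in step 9, so the product is racemic and its relative configuration is of no consequence. The step needs conjugate over carbonyl addition and must avoid γ-deprotonation and self-condensation of the enone: reversible alkoxide conditions return any carbonyl adduct to the conjugate pathway, and slow addition of 8 to the preformed ester enolate keeps free enone and free alkoxide low.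

Step 7
Reactants: 10 trans-4-[2,5-bis(benzyloxy)phenyl]-5-[2-(3-benzyloxyphenyl)ethyl]cyclohexane-1,3-dione
Product: 11 trans-6-[2,5-bis(benzyloxy)phenyl]-5-[2-(3-benzyloxyphenyl)ethyl]-3-methoxycyclohex-2-en-1-one (racemic)
Conditions: TsOH·H2O (cat.), MeOH, 3 Å MS, 50 °C
Reagents that add atoms: methanol, CO
Why: Acid-catalysed enol etherification of a 1,3-dione under equilibrium control, in which the C3 carbonyl (ring A numbering) is shielded by the ortho-substituted ring B on C2, so methanol should exchange at the open C5 carbonyl and give the less congested enol ether, with the trans arrangement kept by enolization.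

Step 8
Reactants: 11 trans-6-[2,5-bis(benzyloxy)phenyl]-5-[2-(3-benzyloxyphenyl)ethyl]-3-methoxycyclohex-2-en-1-one
Product: 12 2-[2,5-bis(benzyloxy)phenyl]-3-[2-(3-benzyloxyphenyl)ethyl]-5-methoxy-1-(trimethylsilyloxy)cyclohexa-1,5-diene (racemic)
Conditions: LiN(iPr)2 (1.2 equiv), THF, −78 °C; TMSCl, −78 to 0 °C
Reagents that add atoms: chlorotrimethylsilane, C[Si](C)(C)Cl
Why: Kinetic α′-deprotonation of a 3-alkoxy enone (as in Stork–Danheiser chemistry) at the benzylic C2–H followed by O-silylation gives the cross-conjugated silyl dienol ether, which is already a dihydroarene; the γ-enolate, should it form, would give an isomeric silyloxydiene that converges on the same phenol in step 9.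

Step 9
Reactants: 12 2-[2,5-bis(benzyloxy)phenyl]-3-[2-(3-benzyloxyphenyl)ethyl]-5-methoxy-1-(trimethylsilyloxy)cyclohexa-1,5-diene
Product: 14 2-[2,5-bis(benzyloxy)phenyl]-3-[2-(3-benzyloxyphenyl)ethyl]-5-methoxyphenol, via dienone tautomer 13 (not isolated)
Conditions: Pd(OAc)2 (1.1 equiv), MeCN, rt; filtration through Celite
Reagents that add atoms: none
Why: Saegusa–Ito oxidation, in which Pd(OAc)2 turns the silyl enol ether into a divalent palladium enolate at C2, syn β-hydride elimination from C1 (palladium enters anti to the chain, hence syn to that hydrogen) gives dienone 13 and zerovalent palladium, and 13 tautomerizes at once to the phenol because its only sp3 carbon is a CH2 para to the carbonyl.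

Step 10
Reactants: 14 2-[2,5-bis(benzyloxy)phenyl]-3-[2-(3-benzyloxyphenyl)ethyl]-5-methoxyphenol
Product: 15 6-[2-(3-hydroxyphenyl)ethyl]-4-methoxybiphenyl-2,2',5'-triol (CNP0121738.0)
Conditions: H2 (1 atm), 10% Pd/C, EtOAc/MeOH, rt; work-up under N2
Reagents that add atoms: none
Why: Catalytic hydrogenolysis of the three aryl benzyl ethers over Pd/C leaves the aryl methyl ether, the arenes and the diarylethane untouched, and inert work-up keeps the hydroquinone from oxidizing to the quinone.

**Compound list**

1 | homogentisic acid | OC(=O)Cc1cc(O)ccc1O | starting material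
2 | methyl 2-(2,5-dihydroxyphenyl)acetate | COC(=O)Cc1cc(O)ccc1O | intermediate
3 | methyl 2-[2,5-bis(benzyloxy)phenyl]acetate | COC(=O)Cc1cc(OCc2ccccc2)ccc1OCc1ccccc1 | intermediate
4 | 3-(3-hydroxyphenyl)propanoic acid | OC(=O)CCc1cccc(O)c1 | starting material
5 | benzyl 3-(3-benzyloxyphenyl)propanoate | O=C(CCc1cccc(OCc2ccccc2)c1)OCc1ccccc1 | intermediate
6 | 3-(3-benzyloxyphenyl)propanal | O=CCCc1cccc(OCc2ccccc2)c1 | intermediate
7 | 1-(triphenylphosphoranylidene)propan-2-one | CC(=O)C=P(c1ccccc1)(c1ccccc1)c1ccccc1 | starting material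
8 | (E)-6-(3-benzyloxyphenyl)hex-3-en-2-one | CC(=O)/C=C/CCc1cccc(OCc2ccccc2)c1 | intermediate
9 | methyl 2-[2,5-bis(benzyloxy)phenyl]-3-[2-(3-benzyloxyphenyl)ethyl]-5-oxohexanoate (racemic, both diastereomers, present as its potassium enolate) | COC(=O)C(c1cc(OCc2ccccc2)ccc1OCc1ccccc1)C(CCc1cccc(OCc2ccccc2)c1)CC(C)=O | intermediate
10 | trans-4-[2,5-bis(benzyloxy)phenyl]-5-[2-(3-benzyloxyphenyl)ethyl]cyclohexane-1,3-dione (racemic, one enantiomer drawn) | O=C1CC(=O)[C@@H](c2cc(OCc3ccccc3)ccc2OCc2ccccc2)[C@H](CCc2cccc(OCc3ccccc3)c2)C1 | intermediate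
11 | trans-6-[2,5-bis(benzyloxy)phenyl]-5-[2-(3-benzyloxyphenyl)ethyl]-3-methoxycyclohex-2-en-1-one (racemic, one enantiomer drawn) | COC1=CC(=O)[C@@H](c2cc(OCc3ccccc3)ccc2OCc2ccccc2)[C@H](CCc2cccc(OCc3ccccc3)c2)C1 | intermediate
12 | 2-[2,5-bis(benzyloxy)phenyl]-3-[2-(3-benzyloxyphenyl)ethyl]-5-methoxy-1-(trimethylsilyloxy)cyclohexa-1,5-diene (racemic, one enantiomer drawn) | COC1=CC(O[Si](C)(C)C)=C(c2cc(OCc3ccccc3)ccc2OCc2ccccc2)[C@H](CCc2cccc(OCc3ccccc3)c2)C1 | intermediate
13 | 2-[2,5-bis(benzyloxy)phenyl]-3-[2-(3-benzyloxyphenyl)ethyl]-5-methoxycyclohexa-2,5-dien-1-one | COC1=CC(=O)C(c2cc(OCc3ccccc3)ccc2OCc2ccccc2)=C(CCc2cccc(OCc3ccccc3)c2)C1 | intermediate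
14 | 2-[2,5-bis(benzyloxy)phenyl]-3-[2-(3-benzyloxyphenyl)ethyl]-5-methoxyphenol | COc1cc(O)c(-c2cc(OCc3ccccc3)ccc2OCc2ccccc2)c(CCc2cccc(OCc3ccccc3)c2)c1 | intermediate
15 | 6-[2-(3-hydroxyphenyl)ethyl]-4-methoxybiphenyl-2,2',5'-triol | COc1cc(O)c(-c2cc(O)ccc2O)c(CCc2cccc(O)c2)c1 | target

**Totals**

Total step count: 10. Longest linear sequence: 8 steps (steps 3–10, from 4).

**Steps most likely to fail**

Step 6. The enone may be deprotonated at its γ-position by alkoxide and self-condense, or the conjugate addition may revert before the slower Claisen closure, so that the cascade stalls at open-chain material. Fallback, setting out from 3 and coming back at 10: the two bonds are made in separate operations without free alkoxide in the addition. Ester 3 is converted with LiN(iPr)2 and TMSCl in THF at −78 °C into the trimethylsilyl ketene acetal F1. A Mukaiyama–Michael addition of F1 to enone 8 promoted by TiCl4 in CH2Cl2 at −78 °C, followed by aqueous work-up, should give keto ester 9, now isolated. NaOMe in MeOH at reflux then closes 9 to dione 10 by Claisen condensation.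

Step 7. Methanol may also exchange at the shielded carbonyl, so that regiocontrol is incomplete and an isomeric enol ether is carried on to the isomeric methyl ether. Fallback, setting out from 10 and coming back at 15: the two ring-A oxygens are told apart after aromatization, by steric size instead of by equilibrium.
- Dione 10 is doubly deprotonated and silylated (LiN(iPr)2, 2.3 equiv, THF, −78 to 0 °C; TMSCl) to the bis(trimethylsilyloxy)cyclohexadiene F2; either dienolate regioisomer serves.
- DDQ in CH2Cl2 at rt dehydrogenates it to the resorcinol bis(trimethylsilyl) ether F3, and K2CO3 in MeOH frees the resorcinol F4.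
- TIPSCl and imidazole in DMF should silylate only the open hydroxyl on C5, giving the monosilyl ether F5.
- NaH and BnBr in THF/DMF at 0 °C benzylate the hydroxyl beside ring B, giving the benzyl ether F6.
- CsF and MeI in DMF exchange the silyl group for methyl in one flask, giving the tetrabenzyl methyl ether F7.
- Hydrogenolysis as in step 10, now of four benzyl ethers, gives 15.

Step 9. Transmetalation and β-hydride elimination may be slow at the fully substituted, aryl-bearing enol carbon, so that protodesilylation back to 11 outruns dehydrogenation. Fallback, setting out from 11 and coming back at 14: the double bond is introduced by selenoxide elimination. The lithium enolate of 11 (LiN(iPr)2, THF, −78 °C) is quenched with PhSeCl to give the α-phenylselanyl ketone F8, with selenium expected anti to the chain and hence cis to the hydrogen on the neighbouring carbon. H2O2 and pyridine in CH2Cl2 at 0 °C oxidize it to the selenoxide F9, whose syn-elimination gives dienone 13 and, by tautomerization, phenol 14.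

**Further compounds**

F1 | step 6 | [2-[2,5-bis(benzyloxy)phenyl]-1-methoxyethenyl]oxy(trimethyl)silane (E/Z mixture) | COC(O[Si](C)(C)C)=Cc1cc(OCc2ccccc2)ccc1OCc1ccccc1
F2 | step 7 | 2-[2,5-bis(benzyloxy)phenyl]-3-[2-(3-benzyloxyphenyl)ethyl]-1,5-bis(trimethylsilyloxy)cyclohexa-1,5-diene (racemic, one enantiomer drawn) | C[Si](C)(C)OC1=CC(O[Si](C)(C)C)=C(c2cc(OCc3ccccc3)ccc2OCc2ccccc2)[C@H](CCc2cccc(OCc3ccccc3)c2)C1
F3 | step 7 | 4-[2,5-bis(benzyloxy)phenyl]-5-[2-(3-benzyloxyphenyl)ethyl]-1,3-bis(trimethylsilyloxy)benzene | C[Si](C)(C)Oc1cc(O[Si](C)(C)C)c(-c2cc(OCc3ccccc3)ccc2OCc2ccccc2)c(CCc2cccc(OCc3ccccc3)c2)c1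
F4 | step 7 | 4-[2,5-bis(benzyloxy)phenyl]-5-[2-(3-benzyloxyphenyl)ethyl]benzene-1,3-diol | Oc1cc(O)c(-c2cc(OCc3ccccc3)ccc2OCc2ccccc2)c(CCc2cccc(OCc3ccccc3)c2)c1
F5 | step 7 | 2-[2,5-bis(benzyloxy)phenyl]-3-[2-(3-benzyloxyphenyl)ethyl]-5-(triisopropylsilyloxy)phenol | CC(C)[Si](Oc1cc(O)c(-c2cc(OCc3ccccc3)ccc2OCc2ccccc2)c(CCc2cccc(OCc3ccccc3)c2)c1)(C(C)C)C(C)C
F6 | step 7 | [3-benzyloxy-4-[2,5-bis(benzyloxy)phenyl]-5-[2-(3-benzyloxyphenyl)ethyl]phenoxy]triisopropylsilane | CC(C)[Si](Oc1cc(OCc2ccccc2)c(-c2cc(OCc3ccccc3)ccc2OCc2ccccc2)c(CCc2cccc(OCc3ccccc3)c2)c1)(C(C)C)C(C)C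
F7 | step 7 | 1-benzyloxy-2-[2,5-bis(benzyloxy)phenyl]-3-[2-(3-benzyloxyphenyl)ethyl]-5-methoxybenzene | COc1cc(OCc2ccccc2)c(-c2cc(OCc3ccccc3)ccc2OCc2ccccc2)c(CCc2cccc(OCc3ccccc3)c2)c1
F8 | step 9 | 6-[2,5-bis(benzyloxy)phenyl]-5-[2-(3-benzyloxyphenyl)ethyl]-3-methoxy-6-(phenylselanyl)cyclohex-2-en-1-one (racemic, Se cis to H-5, one enantiomer drawn) | COC1=CC(=O)[C@@](c2cc(OCc3ccccc3)ccc2OCc2ccccc2)([Se]c2ccccc2)[C@H](CCc2cccc(OCc3ccccc3)c2)C1
F9 | step 9 | 6-[2,5-bis(benzyloxy)phenyl]-5-[2-(3-benzyloxyphenyl)ethyl]-3-methoxy-6-(phenylseleninyl)cyclohex-2-en-1-one (racemic, mixture at selenium) | COC1=CC(=O)[C@@](c2cc(OCc3ccccc3)ccc2OCc2ccccc2)([Se](=O)c2ccccc2)[C@H](CCc2cccc(OCc3ccccc3)c2)C1
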